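**Retrosynthetic overview**

1. The target is the C5–O ester of the cis lactone (5S,6S)-5-hydroxy-6-[(E)-propenyl]-5,6-dihydro-2H-pyran-2-one (ring O1, C2–C6) with (2E,4E,6S)-4,6-dimethyldodeca-2,4-dienoic acid (C1'–C12'); this ester bond is made last.
2. The strategy rests on the side-chain stereocentre C6', which carries H and three carbon groups: CH3, the n-hexyl chain C7'–C12' and the alkenyl carbon C5' of the E C4'(CH3)=C5' bond. The C6'–CH3 and C5'–C6' bonds are both made on one boron atom by two consecutive 1,2-shifts (lithiation–borylation, then Zweifel olefination) from a heptyl benzoate, MeBpin and a Z-alkenyl iodide.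
3. The C1'–C3' end is added afterwards; C2'=C3' comes from a Horner–Wadsworth–Emmons reaction on the enal.
4. The dihydropyranone is the only ring. C5 and C6 are set by a syn-alkoxyallylboration of crotonaldehyde, and the ring is closed once, at C3=C4, by ring-closing metathesis of an acrylate.

Key step: step 4

Remark: the two halves of step 4 are established reactions; that they can follow each other in one flask, with sparteine and lithium 2,4,6-triisopropylbenzoate still present, is assumed.

**Route**

Step 1
Reactants: 1 heptan-1-ol; 2 2,4,6-triisopropylbenzoyl chloride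
Product: 3 heptyl 2,4,6-triisopropylbenzoate
Conditions: Et3N, DMAP (cat.), CH2Cl2, rt → 40 °C
Reagents that add atoms: none
Why: DMAP-catalysed esterification of an unhindered primary alcohol with the hindered acyl chloride should give the ester, whose shielded carbonyl later resists attack by s-BuLi.

Step 2
Reactants: 4 prop-2-yn-1-ol
Product: 6 (Z)-3-iodo-2-methylprop-2-en-1-ol, via cyclic alkenylmagnesium alkoxide 5 (not isolated)
Conditions: MeMgBr, CuI (cat.), THF, −10 °C → rt; then I2, THF, −10 °C → 0 °C; aq. NH4Cl
Reagents that add atoms: methylmagnesium bromide, C[Mg]Br; iodine, II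
Why: Hydroxyl-directed, CuI-catalysed anti-carbomagnesiation of the alkyne (Duboudin-type Grignard addition) should place CH3 on C2 and magnesium on C3 inside chelate 5, cis to CH2O, and iodinolysis with retention then gives the Z-iodide.

Step 3
Reactants: 6 (Z)-3-iodo-2-methylprop-2-en-1-ol
Product: 7 (Z)-tert-butyl[(3-iodo-2-methylallyl)oxy]dimethylsilane
Conditions: TBSCl, imidazole, CH2Cl2, 0 °C → rt
Reagents that add atoms: tert-butyldimethylsilyl chloride, CC(C)(C)[Si](C)(C)Cl
Why: Imidazole-mediated silylation of the primary allylic alcohol should proceed without touching the alkenyl iodide or its geometry.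

Step 4
Reactants: 3 heptyl 2,4,6-triisopropylbenzoate; 8 2,4,4,5,5-pentamethyl-1,3,2-dioxaborolane (MeBpin); 7 (Z)-tert-butyl[(3-iodo-2-methylallyl)oxy]dimethylsilane
Product: 14 (S,E)-tert-butyl[(2,4-dimethyldec-2-en-1-yl)oxy]dimethylsilane, via lithiated benzoate 9 (not isolated), via methyl boronate complex 10 (not isolated), via sec-alkyl boronic ester 11 (not isolated), via alkenyllithium 12 (not isolated), via alkenyl boronate complex 13 (not isolated)
Conditions: 3 (slight excess over 8), s-BuLi, (−)-sparteine, Et2O, −78 °C; 8, −78 °C → 35 °C; recool, 12 (from 7, t-BuLi, Et2O, −78 °C), then THF, −78 °C; I2, MeOH, −78 °C; NaOMe, MeOH, −78 °C → rt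
Reagents that add atoms: none
Why: The s-BuLi/(−)-sparteine complex should remove the pro-S α-hydrogen of 3 (Hoppe-type deprotonation) to give the configurationally stable carbenoid 9, which 8 borylates with retention to 10; on warming, the methyl group shifts from boron to carbon anti to the departing benzoate (1,2-metallate rearrangement, inversion at carbon), which fixes C6' as S in 11. Alkenyllithium 12, formed from 7 with retention of the Z geometry, adds to 11 to give 13; I2 then adds to the alkene of 13 and triggers the shift of the sec-alkyl group from boron to C5' with retention at C6', after which NaOMe induces anti elimination of boron and iodine (Zweifel olefination). The closest known reactions are the lithiation–borylation of primary 2,4,6-triisopropylbenzoates with pinacol boronic esters and the Zweifel olefination of secondary pinacol boronic esters, here run one after the other in one flask. No ring is closed. The C6' stereocentre is controlled by the diamine, and the C4'=C5' geometry by the anti migration and anti elimination, which together invert the alkenyl geometry, so the Z-iodide (iodine cis to CH2OSi) should deliver the E alkene. The step needs a single homologation and a clean second boronate: the bulky benzoate blocks carbonyl attack and acts as leaving group, 8 is the limiting component so none is left to consume 12, surplus 9 decays on warming before 12 is added, and 12 is kept in Et2O at −78 °C until it meets 11 to suppress O-to-C silyl migration.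

Step 5
Reactants: 14 (S,E)-tert-butyl[(2,4-dimethyldec-2-en-1-yl)oxy]dimethylsilane
Product: 15 (2E,4S)-2,4-dimethyldec-2-en-1-ol
Conditions: n-Bu4NF, THF, 0 °C → rt
Reagents that add atoms: none
Why: Fluoride-mediated Si–O cleavage should free the allylic alcohol without affecting the alkene geometry or the C4 stereocentre.

Step 6
Reactants: 15 (2E,4S)-2,4-dimethyldec-2-en-1-ol
Product: 16 (2E,4S)-2,4-dimethyldec-2-enal
Conditions: MnO2 (excess), CH2Cl2, rt
Reagents that add atoms: none
Why: MnO2 oxidation of an allylic alcohol is neutral and heterogeneous, so the γ-stereocentre and the E geometry should be preserved.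

Step 7
Reactants: 16 (2E,4S)-2,4-dimethyldec-2-enal
Product: 17 ethyl (2E,4E,6S)-4,6-dimethyldodeca-2,4-dienoate
Conditions: (EtO)2P(O)CH2CO2Et, NaH, THF, 0 °C; then 16, 0 °C → rt
Reagents that add atoms: triethyl phosphonoacetate, CCOC(=O)CP(=O)(OCC)OCC
Why: Horner–Wadsworth–Emmons olefination with the phosphonate deprotonated beforehand should give the E C2'=C3' bond and leaves no free base to deprotonate the γ-position of the enal.

Step 8
Reactants: 17 ethyl (2E,4E,6S)-4,6-dimethyldodeca-2,4-dienoate
Product: 18 (2E,4E,6S)-4,6-dimethyldodeca-2,4-dienoic acid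
Conditions: LiOH, THF/MeOH/H2O, rt; then 1 M HCl
Reagents that add atoms: lithium hydroxide, [Li+].[OH-]
Why: Saponification of the ethyl ester should give the acid after acidification, the remote C6' hydrogen not being acidic under these conditions.

Step 9
Reactants: 19 (E)-but-2-enal (crotonaldehyde); 20 3-(methoxymethoxy)prop-1-ene
Product: 22 (3S,4S,5E)-3-(methoxymethoxy)hepta-1,5-dien-4-ol, via alkoxyallylborane 21 (not isolated)
Conditions: 20, s-BuLi, THF, −78 °C; (+)-Ipc2BOMe (made from (−)-α-pinene), −78 °C; BF3·OEt2, −78 °C; 19, −78 °C; then NaOH, H2O2, 0 °C → rt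
Reagents that add atoms: none
Why: In this Brown asymmetric alkoxyallylboration the Z-γ-alkoxyallylborane 21 should add 1,2 to the aldehyde through a chair six-membered transition state, so the Z geometry gives the syn 3,4-relationship and the isopinocampheyl groups from (−)-α-pinene are expected to direct attack to the Re face, setting 3S and 4S.

Step 10
Reactants: 22 (3S,4S,5E)-3-(methoxymethoxy)hepta-1,5-dien-4-ol
Product: 23 (3S,4S,5E)-3-(methoxymethoxy)hepta-1,5-dien-4-yl prop-2-enoate
Conditions: acryloyl chloride, Et3N, DMAP (cat.), CH2Cl2, 0 °C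
Reagents that add atoms: acryloyl chloride, C=CC(=O)Cl
Why: O-Acylation of the only free hydroxyl should give the acrylate, the MOM ether keeping the second oxygen blocked.

Step 11
Reactants: 23 (3S,4S,5E)-3-(methoxymethoxy)hepta-1,5-dien-4-yl prop-2-enoate
Product: 24 (5S,6S)-5-(methoxymethoxy)-6-[(E)-prop-1-en-1-yl]-5,6-dihydro-2H-pyran-2-one
Conditions: second-generation Grubbs catalyst (H2IMes)(PCy3)Cl2Ru=CHPh (5 mol %), CH2Cl2 (dilute), 40 °C
Reagents that add atoms: none
Why: In this ring-closing metathesis the ruthenium carbene should form at the terminal vinyl group and close onto the acrylate to the six-membered unsaturated lactone with loss of ethene, whereas the 1,2-disubstituted propenyl group reacts more slowly and could only close a five-membered butenolide; C5 and C6 are not touched.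

Step 12
Reactants: 24 (5S,6S)-5-(methoxymethoxy)-6-[(E)-prop-1-en-1-yl]-5,6-dihydro-2H-pyran-2-one
Product: 26 (5S,6S)-5-hydroxy-6-[(E)-prop-1-en-1-yl]-5,6-dihydro-2H-pyran-2-one, via bromomethyl ether 25 (not isolated)
Conditions: Me2BBr, CH2Cl2, −78 °C; then aq. NaHCO3, THF, 0 °C
Reagents that add atoms: none
Why: In this Guindon-type acetal cleavage Me2BBr should complex the methoxy oxygen and bromide open the acetal at −78 °C to 25, which hydrolyses on bicarbonate work-up, while the lactone, both alkenes and both stereocentres stay untouched at this temperature.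

Step 13
Reactants: 18 (2E,4E,6S)-4,6-dimethyldodeca-2,4-dienoic acid; 26 (5S,6S)-5-hydroxy-6-[(E)-prop-1-en-1-yl]-5,6-dihydro-2H-pyran-2-one
Product: 28 (2S,3S)-6-oxo-2-[(E)-prop-1-en-1-yl]-3,6-dihydro-2H-pyran-3-yl (2E,4E,6S)-4,6-dimethyldodeca-2,4-dienoate (CNP0240957.1), via mixed anhydride 27 (not isolated)
Conditions: 2,4,6-trichlorobenzoyl chloride, Et3N, toluene, rt; then 26, DMAP, toluene, 0 °C → rt
Reagents that add atoms: none
Why: In this Yamaguchi esterification DMAP should take the dienoyl group from the less hindered carbonyl of 27 and pass it to the C5 hydroxyl, and since the C5–O bond is never broken the cis (5S,6S) configuration is retained.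

**Compound list**

1 | heptan-1-ol | CCCCCCCO | starting material
2 | 2,4,6-triisopropylbenzoyl chloride | CC(C)c1cc(C(C)C)c(C(=O)Cl)c(C(C)C)c1 | starting material
3 | heptyl 2,4,6-triisopropylbenzoate | CCCCCCCOC(=O)c1c(C(C)C)cc(C(C)C)cc1C(C)C | intermediate
4 | prop-2-yn-1-ol (propargyl alcohol) | C#CCO | starting material
5 | 4-methyl-2,5-dihydro-1,2-oxamagnesole (cyclic alkenylmagnesium alkoxide) | CC1=C[Mg]OC1 | intermediate
6 | (Z)-3-iodo-2-methylprop-2-en-1-ol | I/C=C(C)\CO | intermediate
7 | (Z)-tert-butyl[(3-iodo-2-methylallyl)oxy]dimethylsilane | I/C=C(C)\CO[Si](C)(C)C(C)(C)C | intermediate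
8 | 2,4,4,5,5-pentamethyl-1,3,2-dioxaborolane (MeBpin) | CB1OC(C)(C)C(C)(C)O1 | starting material
9 | (S)-1-lithioheptyl 2,4,6-triisopropylbenzoate (as its (−)-sparteine complex) | CCCCCC[C@H]([Li])OC(=O)c1c(C(C)C)cc(C(C)C)cc1C(C)C | intermediate
10 | lithium methyl(pinacolato)[(S)-1-(2,4,6-triisopropylbenzoyloxy)heptyl]borate | [Li+].CCCCCC[C@@H](OC(=O)c1c(C(C)C)cc(C(C)C)cc1C(C)C)[B-]1(C)OC(C)(C)C(C)(C)O1 | intermediate
11 | (S)-4,4,5,5-tetramethyl-2-(octan-2-yl)-1,3,2-dioxaborolane | CCCCCC[C@H](C)B1OC(C)(C)C(C)(C)O1 | intermediate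
12 | (Z)-[3-(tert-butyldimethylsilyloxy)-2-methylprop-1-en-1-yl]lithium | [Li]/C=C(C)\CO[Si](C)(C)C(C)(C)C | intermediate
13 | lithium [(Z)-3-(tert-butyldimethylsilyloxy)-2-methylprop-1-en-1-yl][(S)-octan-2-yl](pinacolato)borate | [Li+].CCCCCC[C@H](C)[B-]1(/C=C(C)\CO[Si](C)(C)C(C)(C)C)OC(C)(C)C(C)(C)O1 | intermediate
14 | (S,E)-tert-butyl[(2,4-dimethyldec-2-en-1-yl)oxy]dimethylsilane | CC(C)(C)[Si](C)(C)OC/C(C)=C/[C@@H](C)CCCCCC | intermediate
15 | (2E,4S)-2,4-dimethyldec-2-en-1-ol | OC/C(C)=C/[C@@H](C)CCCCCC | intermediate
16 | (2E,4S)-2,4-dimethyldec-2-enal | O=C/C(C)=C/[C@@H](C)CCCCCC | intermediate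
17 | ethyl (2E,4E,6S)-4,6-dimethyldodeca-2,4-dienoate | CCOC(=O)/C=C/C(C)=C/[C@@H](C)CCCCCC | intermediate
18 | (2E,4E,6S)-4,6-dimethyldodeca-2,4-dienoic acid | OC(=O)/C=C/C(C)=C/[C@@H](C)CCCCCC | intermediate
19 | (E)-but-2-enal (crotonaldehyde) | C/C=C/C=O | starting material
20 | 3-(methoxymethoxy)prop-1-ene | C=CCOCOC | starting material
21 | [(Z)-3-(methoxymethoxy)allyl]diisopinocampheylborane (isopinocampheyl groups from (−)-α-pinene) | COCO/C=C\CB([C@H]1C[C@H]2C[C@@H]([C@@H]1C)C2(C)C)[C@H]1C[C@H]2C[C@@H]([C@@H]1C)C2(C)C | intermediate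
22 | (3S,4S,5E)-3-(methoxymethoxy)hepta-1,5-dien-4-ol | C/C=C/[C@H](O)[C@@H](OCOC)C=C | intermediate
23 | (3S,4S,5E)-3-(methoxymethoxy)hepta-1,5-dien-4-yl prop-2-enoate | C/C=C/[C@H](OC(=O)C=C)[C@@H](OCOC)C=C | intermediate
24 | (5S,6S)-5-(methoxymethoxy)-6-[(E)-prop-1-en-1-yl]-5,6-dihydro-2H-pyran-2-one | C/C=C/[C@@H]1OC(=O)C=C[C@@H]1OCOC | intermediate
25 | (5S,6S)-5-(bromomethoxy)-6-[(E)-prop-1-en-1-yl]-5,6-dihydro-2H-pyran-2-one | C/C=C/[C@@H]1OC(=O)C=C[C@@H]1OCBr | intermediate
26 | (5S,6S)-5-hydroxy-6-[(E)-prop-1-en-1-yl]-5,6-dihydro-2H-pyran-2-one | C/C=C/[C@@H]1OC(=O)C=C[C@@H]1O | intermediate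
27 | (2E,4E,6S)-4,6-dimethyldodeca-2,4-dienoic 2,4,6-trichlorobenzoic anhydride | O=C(OC(=O)c1c(Cl)cc(Cl)cc1Cl)/C=C/C(C)=C/[C@@H](C)CCCCCC | intermediate
28 | (2S,3S)-6-oxo-2-[(E)-prop-1-en-1-yl]-3,6-dihydro-2H-pyran-3-yl (2E,4E,6S)-4,6-dimethyldodeca-2,4-dienoate (CNP0240957.1) | C/C=C/[C@@H]1OC(=O)C=C[C@@H]1OC(=O)/C=C/C(C)=C/[C@@H](C)CCCCCC | target

**Step count**

Total: 13 steps (8 to the acid 18, 4 to the hydroxy lactone 26, 1 coupling).
Longest linear sequence: 8 steps (steps 2, 3, 4, 5, 6, 7, 8 and 13, from 4 to 28).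

**Steps most likely to fail**

Step 4. Methyl is a slow migrating group, so boronate 10 may revert or undergo oxygen migration before the C–C shift, lowering conversion or enantiomeric purity. In the second stage the lithium carboxylate, sparteine and carbenoid residues may intercept 12 or the iodine, and 12 may undergo O-to-C silyl shift if it warms. The fallback sets out from 2 and 7 and comes back at 14; it reverses the roles of the two alkyl partners and separates the two stages. Compound 2 is esterified with ethanol (Et3N, DMAP) to ethyl 2,4,6-triisopropylbenzoate F1. F1 is deprotonated with s-BuLi/(+)-sparteine (Et2O, −78 °C) to (R)-1-lithioethyl 2,4,6-triisopropylbenzoate F2, which is trapped with commercial 2-hexyl-4,4,5,5-tetramethyl-1,3,2-dioxaborolane as lithium hexyl(pinacolato)[(R)-1-(2,4,6-triisopropylbenzoyloxy)ethyl]borate F3. The primary hexyl group, a better migrating group than methyl, shifts with inversion and should give the same (S)-boronic ester 11, which is isolated and purified. In a separate flask 11 is combined with 12 (from 7 and t-BuLi) and treated with I2 and NaOMe to give 14.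

Step 12. The freed C5 hydroxyl may attack the lactone carbonyl under Lewis acid (ring contraction to the butenolide), or the allylic C6–O bond may ionise during acetal cleavage. The fallback sets out from 23 and comes back at 26; the acetal is cleaved before the ring exists. Compound 23 with Me2BBr (CH2Cl2, −78 °C) gives (3S,4S,5E)-3-(bromomethoxy)hepta-1,5-dien-4-yl prop-2-enoate F4, which hydrolyses on NaHCO3 work-up to (3S,4S,5E)-3-hydroxyhepta-1,5-dien-4-yl prop-2-enoate F5. Ring-closing metathesis of F5 with (H2IMes)(PCy3)Cl2Ru=CHPh then forms 26 directly under neutral conditions, the free allylic hydroxyl also favouring carbene formation at the adjacent vinyl group.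

Step 13. The hydroxy lactone 26 may isomerise or eliminate under Et3N/DMAP, and the conjugated dienoyl group is a slow acyl donor, so acylation may occur at the aryl carbonyl of the mixed anhydride. The fallback sets out from 23 and 18 and comes back at 28; the ester is made before the ring. The hydroxy acrylate F5, made from 23 as in the fallback to step 12, is esterified with 18 (DCC, DMAP cat., CH2Cl2, 0 °C) to (3S,4S,5E)-4-(prop-2-enoyloxy)hepta-1,5-dien-3-yl (2E,4E,6S)-4,6-dimethyldodeca-2,4-dienoate F6. Ring-closing metathesis of F6 with (H2IMes)(PCy3)Cl2Ru=CHPh between the vinyl and acrylate groups, the internal and conjugated side-chain alkenes being far less reactive, closes the lactone last and gives 28.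

Further compounds
F1 | step 4 | ethyl 2,4,6-triisopropylbenzoate | CCOC(=O)c1c(C(C)C)cc(C(C)C)cc1C(C)C
F2 | step 4 | (R)-1-lithioethyl 2,4,6-triisopropylbenzoate | C[C@@H]([Li])OC(=O)c1c(C(C)C)cc(C(C)C)cc1C(C)C
F3 | step 4 | lithium hexyl(pinacolato)[(R)-1-(2,4,6-triisopropylbenzoyloxy)ethyl]borate | [Li+].C[C@H](OC(=O)c1c(C(C)C)cc(C(C)C)cc1C(C)C)[B-]1(CCCCCC)OC(C)(C)C(C)(C)O1
F4 | step 12 | (3S,4S,5E)-3-(bromomethoxy)hepta-1,5-dien-4-yl prop-2-enoate | C/C=C/[C@H](OC(=O)C=C)[C@@H](OCBr)C=C
F5 | step 12 | (3S,4S,5E)-3-hydroxyhepta-1,5-dien-4-yl prop-2-enoate | C/C=C/[C@H](OC(=O)C=C)[C@@H](O)C=C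
F6 | step 13 | (3S,4S,5E)-4-(prop-2-enoyloxy)hepta-1,5-dien-3-yl (2E,4E,6S)-4,6-dimethyldodeca-2,4-dienoate | C/C=C/[C@H](OC(=O)C=C)[C@H](C=C)OC(=O)/C=C/C(C)=C/[C@@H](C)CCCCCC
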